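**Plan**

1. Numbering follows spiro[5.5]undecane (= chamigrane). Ring B is C1–C6 (C2 Br, C3 Cl/CH3, C6 spiro). Ring A is C6–C11 (C7 =CH2, C8 OH, C9=C10 Br, C11 Me2). The hardest features are the C6–C11 bond between two quaternary carbons and the remote relation of spiro C6 to a diequatorial C2‑Br/C3‑Cl pair.
2. Enabling feature: C6 is stereogenic only because C2 carries Br and C4 does not. Without Br, Cl/CH3 and C8‑OH the skeleton is the achiral 4,4‑disubstituted cyclohexanone 11. Its ring B is halved by the plane through C3, C6 and ring A, and it is locked in one chair by C11 (equatorial) against C7 (axial).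
3. Retrosynthetic cuts: C8–H, C7=C14, C3–Cl, C3–C15 and C2–Br lead back to 11. Ring A of 11 is cut at C10–C11 (two‑carbon ring expansion) to a spiro[3.5]nonanone, which is cut at C6–C11 and C7–C8 ([2+2]).
4. Forward order: ring B is bought. A keteniminium [2+2] builds the cyclobutanone and sets C6–C11. Bromoethynyl addition and radical ring expansion build ring A with Br already on C10. Ring B is then desymmetrised and halogenated. C14 and C8–H come last.
5. Stereochemistry: a chiral lithium amide chooses C2–H over C4–H, which sets C6. Bromide‑exchange equilibration sets C2 (equatorial). Axial methyl delivery and retentive chlorination relay this to C3. CBS reagent control sets C8.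
6. Direct BrCl addition to a Δ2‑chamigrene is avoided, because its diaxial, Markovnikov‑matched path would place Br cis to C7, which is the wrong diastereomer.

Key step: step 6

Assumption: the sense of induction of the chiral base ((R,R) → 6S enol silane 12) and of the CBS catalyst ((S) → 8R) is assigned by analogy with 4‑tert‑butylcyclohexanone and with aryl alkyl ketones; if either is opposite, the equally available enantiomeric reagent is used.

**Step 1**
Reactants: 1 8‑methylene‑1,4‑dioxaspiro[4.5]decane; 2 N,N,2‑trimethylpropanamide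
Product: 5 1,1‑dimethyl‑8,11‑dioxadispiro[3.2.4^7.2^4]tridecan‑2‑one, via keteniminium triflate 3 (not isolated), via cyclobutaniminium triflate 4 (not isolated)
Conditions: Tf2O, 2,4,6‑collidine, ClCH2CH2Cl, 80 °C; then sat. aq NaHCO3, 60 °C
Reagents that add atoms: water O (carbonyl oxygen of 5); triflic anhydride O=S(=O)(OS(=O)(=O)C(F)(F)F)C(F)(F)F (counter‑ion of 3 and 4 only)
Why: Keteniminium–alkene [2+2] cycloaddition, in which the electrophilic central carbon of 3 bonds to the unhindered =CH2 (future C7) and the cation developing at C6 collapses onto the CMe2 terminus, so the congested C6–C11 bond forms inside a four‑membered ring and hydrolysis of 4 gives the ketone without creating a stereocentre.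

**Step 2**
Reactants: 5; 6 ethynylmagnesium bromide
Product: 7 2‑ethynyl‑1,1‑dimethyl‑8,11‑dioxadispiro[3.2.4^7.2^4]tridecan‑2‑ol (racemic)
Conditions: THF, 0 °C → rt; then H2O
Reagents that add atoms: none
Why: 1,2‑Addition of an acetylide to a strained cyclobutanone, where sp2→sp3 strain release outweighs the neopentyl hindrance and enolisation; the racemic carbinol centre is erased in step 4.

**Step 3**
Reactants: 7
Product: 8 2‑(bromoethynyl)‑1,1‑dimethyl‑8,11‑dioxadispiro[3.2.4^7.2^4]tridecan‑2‑ol (racemic)
Conditions: NBS, AgNO3 (10 mol %), acetone, rt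
Reagents that add atoms: N‑bromosuccinimide O=C1CCC(=O)N1Br
Why: Silver‑catalysed bromination of a terminal alkyne through the silver acetylide, which should be faster than a bromonium‑induced semipinacol shift of the cyclobutanol.

**Step 4**
Reactants: 8
Product: 10 10‑bromo‑11,11‑dimethylspiro[5.5]undec‑9‑ene‑3,8‑dione 3‑(ethylene ketal), via tertiary radical 9 (not isolated)
Conditions: [Ir(dF(CF3)ppy)2(5,5′‑d(CF3)bpy)]PF6 (2 mol %), Bu4P+ (MeO)2PO2− (25 mol %), 2,4,6‑triisopropylbenzenethiol (10 mol %), PhCF3 (0.02 M), blue LED, rt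
Reagents that add atoms: none
Why: Proposed new method: proton‑coupled electron transfer from the tertiary O–H gives the cyclobutyloxy radical, whose strain‑driven β‑scission breaks the more substituted C8–C11 bond and gives the tertiary radical 9 next to a bromo‑ynone; this nucleophilic radical should re‑close 6‑endo‑dig at the electrophilic β‑carbon C10 (5‑exo attack at the α‑carbon C9 is polarity‑mismatched, and the two quaternary carbons in the tether favour closure), and the resulting C9 σ‑vinyl radical takes hydrogen from the thiol, so the net change is a redox‑neutral isomerisation that inserts C9 and C10 between C8 and C11 with bromine already on C10; the closest known reaction types are the photocatalytic ring‑opening isomerisation of cycloalkanols through alkoxy radicals and the radical ring expansion of 1‑arylcyclobutanols to 1‑tetralones.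

**Step 5**
Reactants: 10
Product: 11 10‑bromo‑11,11‑dimethylspiro[5.5]undec‑9‑ene‑3,8‑dione (achiral)
Conditions: PPTS (20 mol %), acetone–H2O 9:1, 50 °C
Reagents that add atoms: water O
Why: Mild acid‑catalysed ketal hydrolysis, too weak to hydrolyse the hindered vinylogous acyl bromide, and the product has no stereogenic unit.

**Step 6**
Reactants: 11
Product: 14 (2S,6R)‑2,10‑dibromo‑11,11‑dimethylspiro[5.5]undec‑9‑ene‑3,8‑dione, via enol silane 12 (not isolated), via axial bromide 13 (not isolated)
Conditions: (R,R)‑[PhCH(CH3)]2NH, n‑BuLi, THF, −78 °C; 11 + TMSCl (in situ quench), −100 °C; pentane extraction; NBS, THF, −78 °C; then Bu4NBr (10 mol %), CH2Cl2, rt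
Reagents that add atoms: N‑bromosuccinimide O=C1CCC(=O)N1Br; chlorotrimethylsilane C[Si](C)(C)Cl (stays only in 12)
Why: A C2‑symmetric chiral lithium amide removes one of the two enantiotopic axial α‑hydrogens (C2–H versus C4–H) of the σ‑symmetric ketone and TMSCl traps the enolate as it forms (chiral‑base desymmetrisation of 4‑ and 4,4‑substituted cyclohexanones is the closest known reaction type), after which NBS brominates the enol silane 12 at C2. The selection is meaningful because ring B of 11 populates a single chair, with C11 (CMe2) equatorial and C7 axial, so choosing C2 over C4 by itself turns C6 into a stereocentre (reagent control) although no bond is made or broken at this hindered atom. No ring is closed in this step. The configuration at C2 is set thermodynamically and not by the face of bromination: catalytic bromide interconverts 13 and 14 by SN2 exchange, without enolisation and hence without drift of bromine to C4 that would erode C6, and 13 is drained because its axial bromine clashes 1,3‑diaxially with C7, which leaves the equatorial bromide 14 with Br cis to C11 as in the target. The step needs chemoselectivity for ring B: the only other acidic hydrogens (C7–H2) are neopentyl and lie in the shadow of ring B, and addition of the bulky amide to the vinylogous acyl bromide is blocked at C10 by C11. One operation thus converts a compound without any stereogenic unit into one that carries the spiro stereocentre and the first halogen‑bearing centre, in the relative configuration that direct addition of BrCl to a Δ2‑olefin would not give.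

**Step 7**
Reactants: 14
Product: 15 (2S,3S,6R)‑2,10‑dibromo‑3‑hydroxy‑3,11,11‑trimethylspiro[5.5]undec‑9‑en‑8‑one (CH3 axial; OH equatorial and trans to Br)
Conditions: AlMe3 (4 equiv), toluene, −78 → −30 °C; then H2O
Reagents that add atoms: trimethylaluminium C[Al](C)C
Why: Excess AlMe3 in a hydrocarbon solvent transfers methyl axially to the aluminium‑complexed cyclohexanone (compression effect, reinforced by the equatorial C2–Br), which sets C3 with equatorial OH; the α‑bromo ketone is far more electrophilic than the conjugated, neopentyl‑flanked C8=O, and the non‑basic reagent avoids enolisation.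

**Step 8**
Reactants: 15
Product: 17 (2S,3S,6R)‑2,10‑dibromo‑3‑chloro‑3,11,11‑trimethylspiro[5.5]undec‑9‑en‑8‑one, via chlorosulfite 16 (not isolated)
Conditions: SOCl2 (1.2 equiv), CH2Cl2, −40 °C; then TiCl4 (10 mol %), −40 → 0 °C
Reagents that add atoms: thionyl chloride O=S(Cl)Cl
Why: SNi collapse of the tertiary chlorosulfite returns chloride to the face that oxygen leaves, which is also the only face open if C2–Br bridges the cation (anti opening at the tertiary carbon), so both ionisation modes should give the 2,3‑trans diequatorial bromochloride with retention at C3.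

**Step 9**
Reactants: 17
Product: 20 (2S,3S,6S)‑2,10‑dibromo‑3‑chloro‑3,11,11‑trimethyl‑7‑methylidenespiro[5.5]undec‑9‑en‑8‑one, via Mannich base 18 (not isolated), via ammonium iodide 19 (not isolated)
Conditions: LiHMDS, THF, −78 °C; CH2=NMe2+ I−, −78 °C → rt; MeI, CH2Cl2, rt; sat. aq NaHCO3, rt
Reagents that add atoms: Eschenmoser's salt C=[N+](C)C.[I-]; iodomethane CI (stays only in 19)
Why: Eschenmoser methylenation (α′‑enolate, Mannich reaction, N‑methylation, E1cB loss of NMe3), in which C7–H2 are the only enolisable hydrogens and the equatorial C–Br and C–Cl bonds have no antiperiplanar ring hydrogen, so loss of HX should not compete at −78 °C.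

**Step 10**
Reactants: 20
Product: 21 (2S,3S,6S,8R)‑2,10‑dibromo‑3‑chloro‑3,11,11‑trimethyl‑7‑methylidenespiro[5.5]undec‑9‑en‑8‑ol (target)
Conditions: (S)‑Me‑CBS (20 mol %), catecholborane, toluene, −78 °C; then H2O
Reagents that add atoms: none
Why: Corey–Bakshi–Shibata 1,2‑reduction under reagent control, in which the fully substituted C7 flank acts as the large group and C9–H as the small one so that the (S)‑catalyst should give 8R, while catecholborane at −78 °C avoids hydroboration and 1,4‑reduction of the methylene ketone.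

**Compound list**

1 | 8‑methylene‑1,4‑dioxaspiro[4.5]decane | C=C1CCC2(CC1)OCCO2 | starting material
2 | N,N,2‑trimethylpropanamide | CC(C)C(=O)N(C)C | starting material
3 | tetramethylketeniminium triflate | CC(C)=C=[N+](C)C.[O-]S(=O)(=O)C(F)(F)F | intermediate
4 | N,N‑dimethyliminium triflate of 5 | C[N+](C)=C1CC2(CCC3(CC2)OCCO3)C1(C)C.[O-]S(=O)(=O)C(F)(F)F | intermediate
5 | 1,1‑dimethyl‑8,11‑dioxadispiro[3.2.4^7.2^4]tridecan‑2‑one | O=C1CC2(CCC3(CC2)OCCO3)C1(C)C | intermediate
6 | ethynylmagnesium bromide | C#C[Mg]Br | starting material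
7 | 2‑ethynyl‑1,1‑dimethyl‑8,11‑dioxadispiro[3.2.4^7.2^4]tridecan‑2‑ol (racemic) | OC1(C#C)CC2(CCC3(CC2)OCCO3)C1(C)C | intermediate
8 | 2‑(bromoethynyl)‑1,1‑dimethyl‑8,11‑dioxadispiro[3.2.4^7.2^4]tridecan‑2‑ol (racemic) | OC1(C#CBr)CC2(CCC3(CC2)OCCO3)C1(C)C | intermediate
9 | 2‑[8‑(4‑bromo‑2‑oxobut‑3‑ynyl)‑1,4‑dioxaspiro[4.5]decan‑8‑yl]propan‑2‑yl radical | C[C](C)C1(CC(=O)C#CBr)CCC2(CC1)OCCO2 | intermediate
10 | 10‑bromo‑11,11‑dimethylspiro[5.5]undec‑9‑ene‑3,8‑dione 3‑(ethylene ketal) | O=C1CC2(CCC3(CC2)OCCO3)C(C)(C)C(Br)=C1 | intermediate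
11 | 10‑bromo‑11,11‑dimethylspiro[5.5]undec‑9‑ene‑3,8‑dione | O=C1CCC2(CC1)CC(=O)C=C(Br)C2(C)C | intermediate
12 | (6S)‑10‑bromo‑11,11‑dimethyl‑3‑(trimethylsilyloxy)spiro[5.5]undeca‑2,9‑dien‑8‑one | C1C(=O)C=C(Br)C(C)(C)[C@]12CCC(O[Si](C)(C)C)=CC2 | intermediate
13 | (2R,6R)‑2,10‑dibromo‑11,11‑dimethylspiro[5.5]undec‑9‑ene‑3,8‑dione (axial Br) | C1C(=O)C=C(Br)C(C)(C)[C@]12CCC(=O)[C@H](Br)C2 | intermediate
14 | (2S,6R)‑2,10‑dibromo‑11,11‑dimethylspiro[5.5]undec‑9‑ene‑3,8‑dione (equatorial Br) | C1C(=O)C=C(Br)C(C)(C)[C@]12CCC(=O)[C@@H](Br)C2 | intermediate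
15 | (2S,3S,6R)‑2,10‑dibromo‑3‑hydroxy‑3,11,11‑trimethylspiro[5.5]undec‑9‑en‑8‑one | C1C(=O)C=C(Br)C(C)(C)[C@]12CC[C@](C)(O)[C@@H](Br)C2 | intermediate
16 | chlorosulfite of 15 | C1C(=O)C=C(Br)C(C)(C)[C@]12CC[C@](C)(OS(=O)Cl)[C@@H](Br)C2 | intermediate
17 | (2S,3S,6R)‑2,10‑dibromo‑3‑chloro‑3,11,11‑trimethylspiro[5.5]undec‑9‑en‑8‑one | C1C(=O)C=C(Br)C(C)(C)[C@]12CC[C@](C)(Cl)[C@@H](Br)C2 | intermediate
18 | 7‑[(dimethylamino)methyl] derivative of 17 (C7 epimers) | CN(C)CC1C(=O)C=C(Br)C(C)(C)[C@]12CC[C@](C)(Cl)[C@@H](Br)C2 | intermediate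
19 | 7‑[(trimethylammonio)methyl] derivative of 17, iodide (C7 epimers) | C[N+](C)(C)CC1C(=O)C=C(Br)C(C)(C)[C@]12CC[C@](C)(Cl)[C@@H](Br)C2.[I-] | intermediate
20 | (2S,3S,6S)‑2,10‑dibromo‑3‑chloro‑3,11,11‑trimethyl‑7‑methylidenespiro[5.5]undec‑9‑en‑8‑one | C=C1C(=O)C=C(Br)C(C)(C)[C@]12CC[C@](C)(Cl)[C@@H](Br)C2 | intermediate
21 | (2S,3S,6S,8R)‑2,10‑dibromo‑3‑chloro‑3,11,11‑trimethyl‑7‑methylidenespiro[5.5]undec‑9‑en‑8‑ol | C=C1[C@H](O)C=C(Br)C(C)(C)[C@]12CC[C@](C)(Cl)[C@@H](Br)C2 | target

**Step count and risks**

Total step count: 10. Longest linear sequence: 10.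

Steps most likely to fail:

**Step 4 (Proposed new method).**
- What may go wrong: hydrogen transfer to the tertiary radical before it re‑closes, closure in the 5‑exo mode, or loss of the alkynyl bromine under irradiation.
- The fallback uses known chemistry. It sets out from 5 and returns at 11.
- Compound 5 is condensed with 2‑(aminooxy)‑2‑methylpropanoic acid to the oxime ether acid F1.
- Oxidative photoredox fragmentation–alkynylation with triisopropylsilyl‑ethynylbenziodoxolone follows. The iminyl radical undergoes β‑scission on the CMe2 side and the alkynyl group is transferred to the tertiary radical. This should give the alkynyl nitrile F2.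
- Hot KOH in aqueous ethylene glycol and then dilute HCl should remove silicon and hydrolyse both the nitrile and the ketal, giving the keto acid F3.
- Oxalyl bromide gives the acid bromide F4.
- AlBr3 in CH2Cl2 should close ring A by intramolecular acylation of the terminal alkyne. The acylium bonds to C9 and bromide adds to C10, which gives 11 directly.

**Step 8.**
- What may go wrong: capture of an open, unbridged cation from the axial face (loss of the C3 configuration), elimination towards C4 or C15, or Br/Cl exchange at C10.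
- The fallback sets out from 15 and returns at 17.
- Brief treatment with zinc dust in acetic acid at 0 °C should remove Br and OH reductively and give the Δ2‑olefin F5, which keeps C6.
- mCPBA attacks the face opposite to the axial C7 and gives the epoxide F6.
- LiCl/AcOH opens it trans‑diaxially (Fürst–Plattner) at the secondary C2 to the chlorohydrin F7.
- TMSBr converts the axial tertiary alcohol into the diaxial 3‑bromo‑2‑chloro compound F8.
- Warming in CHCl3 triggers the diaxial→diequatorial rearrangement known for steroidal vicinal dihalides. The antiperiplanar C3–Br assists loss of the strained axial C2–Cl. Bromine ends on C2 and chlorine on C3, each on its own face, which is 17.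

**Step 6 (key step).**
- What may go wrong: incomplete discrimination between the enantiotopic hydrogens, competing deprotonation at C7, or attack of the amide on the bromoenone.
- The fallback sets out from 11 and returns at 14.
- It uses catalytic enamine desymmetrisation instead of a stoichiometric base. The catalyst is a C2‑symmetric 4,5‑diphenylimidazolidine and the Br+ donor is 4,4‑dibromo‑2,6‑di‑tert‑butylcyclohexa‑2,5‑dienone.
- Only the unhindered saturated ketone condenses with the amine.
- The same bromide‑catalysed equilibration follows, and no new isolable compound is made.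

**Further compounds**

F1 | step 4 | 2‑methyl‑2‑({[1,1‑dimethyl‑8,11‑dioxadispiro[3.2.4^7.2^4]tridecan‑2‑ylidene]amino}oxy)propanoic acid | OC(=O)C(C)(C)ON=C1CC2(CCC3(CC2)OCCO3)C1(C)C
F2 | step 4 | {8‑[2‑methyl‑4‑(triisopropylsilyl)but‑3‑yn‑2‑yl]‑1,4‑dioxaspiro[4.5]decan‑8‑yl}acetonitrile | N#CCC1(CCC2(CC1)OCCO2)C(C)(C)C#C[Si](C(C)C)(C(C)C)C(C)C
F3 | step 4 | [1‑(2‑methylbut‑3‑yn‑2‑yl)‑4‑oxocyclohexyl]acetic acid | OC(=O)CC1(CCC(=O)CC1)C(C)(C)C#C
F4 | step 4 | [1‑(2‑methylbut‑3‑yn‑2‑yl)‑4‑oxocyclohexyl]acetyl bromide | BrC(=O)CC1(CCC(=O)CC1)C(C)(C)C#C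
F5 | step 8 | (6S)‑10‑bromo‑3,11,11‑trimethylspiro[5.5]undeca‑2,9‑dien‑8‑one | C1C(=O)C=C(Br)C(C)(C)[C@]12CCC(C)=CC2
F6 | step 8 | (2S,3R,6S)‑10‑bromo‑2,3‑epoxy‑3,11,11‑trimethylspiro[5.5]undec‑9‑en‑8‑one (oxygen trans to C7) | C1C(=O)C=C(Br)C(C)(C)[C@]12CC[C@@]3(C)O[C@H]3C2
F7 | step 8 | (2R,3R,6R)‑10‑bromo‑2‑chloro‑3‑hydroxy‑3,11,11‑trimethylspiro[5.5]undec‑9‑en‑8‑one (Cl and OH diaxial) | C1C(=O)C=C(Br)C(C)(C)[C@]12CC[C@@](C)(O)[C@H](Cl)C2
F8 | step 8 | (2R,3R,6R)‑3,10‑dibromo‑2‑chloro‑3,11,11‑trimethylspiro[5.5]undec‑9‑en‑8‑one (C2‑Cl and C3‑Br diaxial) | C1C(=O)C=C(Br)C(C)(C)[C@]12CC[C@@](C)(Br)[C@H](Cl)C2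
F0 | step 6 | none | none
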